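We choose to count lifetimes before we reckon any yield.

| setting | south | east | winter | spring | noon | summer |
|---|---|---|---|---|---|---|
| starting material | 0.10 M | 0.15 M | 0.20 M | 0.20 M | 0.20 M | 0.20 M |
| reagent | 0.30 M | 0.30 M | 0.300 M | 0.300 M | 0.300 M | 0.300 M |
| second substrate | 1 M | 1 M | 1.00 M | 1.00 M | 1.00 M | 1.00 M |
| protic impurity | 0.040 M | 0.040 M | 0.0400 M | 0.0400 M | 0.0400 M | 0.0400 M |
| temperature | −10 °C | 40 °C | −5 °C | 85 °C | 55 °C | 25 °C |
| remark | run made earlier | run made earlier |  |  |  |  |
| time |  |  | 5.0 h | 5.0 h | 5.0 h | 5.0 h |

south run (percent of the starting material charged)

| time / h | target / % | starting material / % |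
|---|---|---|
| 0.500 | 0.8 | 100.3 |
| 1.50 | 2.3 | 99.2 |
| 3.00 | 5.8 | 96.8 |
| 4.00 | 6.0 | 93.9 |
| 6.00 | 7.1 | 93.7 |

east run (percent of the starting material charged)

| time / min | target / % | starting material / % |
|---|---|---|
| 3.00 | 6.1 | 92.8 |
| 10.0 | 10.3 | 82.7 |
| 20.0 | 17.9 | 67.7 |
| 25.0 | 20.0 | 67.1 |
| 40.0 | 25.1 | 55.3 |

(readings scatter by 1 percentage point)

- the earlier runs were read with a standard deviation of 1 percentage point

- the flask that comes out highest in amount of target, in percent of the starting material charged, or "all alike" when all lie within 1.5 percentage points (winter / spring / noon / summer / all alike)
- target at the end, in percent of the starting material charged, winter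
- target at the end, in percent of the starting material charged, spring
- target at the end, in percent of the starting material charged, noon
- target at the end, in percent of the starting material charged, summer

1. Both earlier runs start at [reagent] = 0.30 M, so we read the loss of starting material as pseudo-first-order. The last readings give k = 0.0108 /h in the south run and 0.889 /h in the east run, so the apparent activation energy, as read, is 60.4 kJ/mol.

2. Carried to the new temperatures, this gives n = 0.0907 for winter, 1.38 for summer, 12.8 for noon and 81.8 for spring. This n, k at the flask's temperature times the time, is our lifetime count.

3. In the first extreme version, [reagent] stands at its charge and converted material stays target, so target is one minus e to the minus n. In the second, conversion is the same, but target keeps the share of the loss read at the east run's last reading, 56.2%.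

4. Winter's count is less than one, and winter's temperature stands near that of the south run, where target matched the loss within scatter. So we commit to about 8.67% for winter. Summer lies in temperature between the two runs, so we place it between 42.1% and 74.8%. The east run's average k over its whole length, as read, is lower than the 1.17 /h read for its first 20.0 min, so reagent may be going, and the large counts for noon and spring may overstate what those flasks convert.

5. The forecast says summer, with winter 10%, spring 14%, noon 30% and summer 43%. Its ground is that “a side path with higher activation energy is opening up”.

6. The simulation gives noon as highest, with winter 9.29%, spring 36.6%, noon 45.1% and summer 17.3%.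

    starting material + reagent → target (k = 3.60 × 10⁻⁴ /M/s, Ea = 62.0 kJ/mol)
    second substrate + reagent → second product (k = 3.70 × 10⁻⁵ /M/s, Ea = 87.0 kJ/mol)
    target ⇌ isomer of the product (K = 2.90, k = 6.10 × 10⁻⁴ /s, Ea = 81.0 kJ/mol, ΔH = −66.0 kJ/mol)
    second substrate + protic impurity → quenched substrate (k = 0.00230 /M/s, Ea = 56.0 kJ/mol)
    (constants at 25 °C)

In noon, starting material became target while reagent stood, but by 2.50 h reagent was down to 0.00702% of its charge, and at 5.00 h starting material still stood at 43.4%. So noon spent 0.835 of its 12.8 counted lifetimes. Summer held 26.3% of its reagent at 5.00 h and spent 1.00 of 1.38, while target turned into isomer of the product, which reached 46.1% against 17.3% target, and that target lies below our bracket.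

7. A neighbour flask repeats winter at 10 °C. Its count is 0.381, which gives 31.7% conversion. The simulation leaves 65.3% starting material and 69% of the reagent, with 14.4% target and 20.4% isomer of the product.

The numbers in the tables come from a simulation with constants of no real substance, noise included.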